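**Plan**

Labdane numbering is used throughout: ring A = C1–C5, C10; ring B = C5–C10; C17 = CH2 on C8; C19 = ester carbon on C4 (β); C20 = formyl carbon on C10; C11–C16 = arm and butenolide.
Enabling feature: in ring B, C5 lies β to both C9 and C20 (a latent 2-alkoxycarbonylcyclohexenone), and C4 carries two carbonyl-level carbons, C19 and C3 (a latent α-formyl ester); C4, C5 and C10 are contiguous.
Cuts, in retrosynthetic order: C20 oxidation level; C12–C13 (lactone enolate alkylation); C8=C17 (Wittig); C9–C11 (Stille at a C9 enol triflate); C2=C3 (metathesis); then C1–C10 and C4–C5 in one operation.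
Forward: ring B is bought as a cyclohexanone; the three-component Michael–allylation sets C4, C5 and C10; metathesis and hydrogenation close ring A; the C9 ketone becomes the C9 arm and the C8 methylene; the butenolide is attached; C20 goes from ester to aldehyde last.
Stereochemistry: C5 and C4 from the cinchona squaramide catalyst; C10 from anti allylation of the enolate; C9 from α-face hydroboration (also expected to be the more stable epimer next to the C8 ketone).

Key step: step 3

Assumption: one of the two pseudoenantiomeric squaramides gives the C5/C4 sense drawn under the conditions of step 3, and the route is written for that catalyst.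

**Route**

Step 1
Reactants: 1 methyl propanoate; 2 methyl formate
Product: 3 methyl 2-formylpropanoate (racemic, largely enolised)
Conditions: NaH, Et2O, 0 °C to rt; aq. HCl work-up
Reagents that add atoms: none
Why: Crossed Claisen condensation in which the non-enolisable formate acylates the propanoate enolate and the product is withdrawn as its sodium enolate, which should drive the equilibrium; the racemate suffices because C2 is re-enolised in step 3.

Step 2
Reactants: 4 tert-butyl 2-oxocyclohexane-1-carboxylate
Product: 7 tert-butyl 6-oxocyclohex-1-ene-1-carboxylate, via selenide 5 (not isolated), via selenoxide 6 (not isolated)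
Conditions: PhSeCl, pyridine, CH2Cl2, 0 °C; then 30% aq. H2O2, 0 °C; solution used at once
Reagents that add atoms: none
Why: α-Selenenylation of the β-keto ester enol and selenoxide syn-elimination toward the only β-hydrogens (ring CH2) should give the doubly activated enone, which is not stored because it dimerises.

Step 3
Reactants: 3 methyl 2-formylpropanoate; 7 tert-butyl 6-oxocyclohex-1-ene-1-carboxylate; 8 allyl bromide
Product: 10 tert-butyl (1R,2S)-2-[(2R)-1-methoxy-2-methyl-1,3-dioxopropan-2-yl]-6-oxo-1-(prop-2-en-1-yl)cyclohexane-1-carboxylate, via Michael adduct 9 (not isolated)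
Conditions: N-[3,5-bis(trifluoromethyl)phenyl]squaramide of 9-amino-9-deoxy-epi-quinine or 9-amino-9-deoxy-epi-quinidine (10 mol%, the pseudoenantiomer that gives the drawn configuration), toluene, −20 °C; then DMF, Cs2CO3, 8, −20 to 0 °C, same flask
Reagents that add atoms: none
Why: The quinuclidine nitrogen of the catalyst deprotonates the enolised formyl ester 3 while the squaramide N–H bonds hold the keto ester of 7, so that C4 adds to the β-carbon C5 in a conjugate addition and leaves the C10 β-keto ester enol 9, whose caesium enolate is then C-allylated by allyl bromide in an SN2 step. The closest known reactions are cinchona squaramide- or thiourea-catalysed Michael additions of α-substituted 1,3-dicarbonyl donors to alkylidene 1,3-dicarbonyl acceptors and the conjugate addition–enolate alkylation of 2-alkoxycarbonylcycloalkenones. No ring closes in this step. C5 is set by the enone face left open by the catalyst and C4 by the face of the hydrogen-bonded enolate presented to it (both catalyst controlled), whereas C10 is set by the substrate, the allyl group entering anti to the bulky C5 substituent of the planar enolate. The step needs C- over O-allylation and trapping before retro-Michael loss of the donor; the soft β-keto ester enolate with allyl bromide should favour carbon, and the doubly activated acceptor together with the low temperature should keep the adduct intact. The product carries the allyl group (C1, C2) and the formyl carbon (C3) trans on ring B, as closure to a trans-fused ring A requires.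

Step 4
Reactants: 10 the keto aldehyde from step 3
Product: 11 tert-butyl (1R,2S)-2-[(2S)-1-methoxy-2-methyl-1-oxobut-3-en-2-yl]-6-oxo-1-(prop-2-en-1-yl)cyclohexane-1-carboxylate
Conditions: Ph3PCH3Br, KOtBu, THF, 0 °C; then 10 (1.05 equiv ylide), −78 to 0 °C
Reagents that add atoms: methyltriphenylphosphonium bromide, C[P+](c1ccccc1)(c1ccccc1)c1ccccc1.[Br-]
Why: Wittig methylenation in which the aldehyde is far more electrophilic than the α-quaternary ketone or the two hindered esters, so one equivalent of ylide at low temperature should convert C3 only; C4 is quaternary and cannot epimerise.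

Step 5
Reactants: 11 the allyl/vinyl diene
Product: 13 20-tert-butyl 19-methyl 9-oxo-11,12,13,14,15,16,17-heptanorlabdane-19,20-dioate (trans-decalin; 4α-CH3, 4β-CO2Me, 5α-H, 10β-CO2tBu), via octalene 12 (not isolated)
Conditions: second-generation Grubbs catalyst RuCl2(=CHPh)(H2IMes)(PCy3) (5 mol%), toluene, 60 °C; then EtOAc, Pd/C, H2 (1 atm), rt
Reagents that add atoms: none
Why: Ring-closing metathesis of the allyl and vinyl groups, which sit gauche as trans neighbours on ring B and are helped by geminal substitution at C4 and C10, should close ring A as a cyclohexene, and heterogeneous hydrogenation then saturates the cis C2=C3 bond without touching ketone or esters; the trans ring fusion is already fixed by C5 and C10.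

Step 6
Reactants: 13 the keto diester
Product: 14 20-tert-butyl 19-methyl 9-(trifluoromethanesulfonyloxy)-11,12,13,14,15,16,17-heptanorlabd-8-ene-19,20-dioate
Conditions: KN(SiMe3)2, THF, −78 °C; PhNTf2, −78 to 0 °C
Reagents that add atoms: N-phenylbis(trifluoromethanesulfonimide), O=S(=O)(N(c1ccccc1)S(=O)(=O)C(F)(F)F)C(F)(F)F
Why: C10 is quaternary, so the potassium enolate can form only toward C8, and O-sulfonylation gives the C8=C9 enol triflate (standard enol triflate formation with a non-nucleophilic base, which avoids retro-Claisen opening).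

Step 7
Reactants: 14 the enol triflate
Product: 15 9-(trifluoromethanesulfonyloxy)-19-methoxy-19-oxo-11,12,13,14,15,16,17-heptanorlabd-8-en-20-oic acid (free C20 acid, C19 methyl ester)
Conditions: CF3CO2H/CH2Cl2 (1:4), 0 °C to rt
Reagents that add atoms: none
Why: Acidolysis of the tert-butyl ester through the tert-butyl cation is placed here because the C9 ketone is masked (no β-keto acid to decarboxylate) and the electron-poor enol triflate and the methyl ester should tolerate the acid.

Step 8
Reactants: 15 the C20 acid
Product: 16 methyl 20-hydroxy-9-(trifluoromethanesulfonyloxy)-11,12,13,14,15,16,17-heptanorlabd-8-en-19-oate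
Conditions: BH3·SMe2, THF, 0 to 50 °C; MeOH quench; crude used directly
Reagents that add atoms: none
Why: Borane reduces carboxylic acids through acyloxyboranes much faster than esters or an electron-poor enol triflate; the neopentyl alcohol is not stored because it could lactonise onto the syn-axial C19 ester.

Step 9
Reactants: 16 the C20 alcohol
Product: 17 methyl 20-(tert-butyldimethylsilyloxy)-9-(trifluoromethanesulfonyloxy)-11,12,13,14,15,16,17-heptanorlabd-8-en-19-oate
Conditions: TBSOTf, 2,6-lutidine, CH2Cl2, −78 °C
Reagents that add atoms: tert-butyldimethylsilyl trifluoromethanesulfonate, CC(C)(C)[Si](C)(C)OS(=O)(=O)C(F)(F)F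
Why: Silyl triflate with a hindered pyridine base silylates hindered neopentyl alcohols rapidly without ever forming an alkoxide, so lactonisation should not compete.

Step 10
Reactants: 17 the silyl ether triflate
Product: 18 methyl 20-(tert-butyldimethylsilyloxy)-13,14,15,16,17-pentanorlabda-8,11-dien-19-oate (C9 vinyl diene)
Conditions: Bu3SnCH=CH2, Pd(PPh3)4 (5 mol%), LiCl, THF, 65 °C
Reagents that add atoms: tributyl(vinyl)stannane, C=C[Sn](CCCC)(CCCC)CCCC
Why: Stille coupling of an enol triflate with a vinylstannane in the presence of chloride is neutral and is known to tolerate a neighbouring quaternary carbon, an ester and a silyl ether; it forms C9–C11.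

Step 11
Reactants: 18 the diene
Product: 21 methyl 20-(tert-butyldimethylsilyloxy)-8α,12-dihydroxy-13,14,15,16,17-pentanorlabdan-19-oate (9α-H), via 9-BBN adduct 19 (not isolated), via bis-borane 20 (not isolated)
Conditions: 9-borabicyclo[3.3.1]nonane (9-BBN, 1.2 equiv), THF, 0 °C to rt; then BH3·THF, 0 °C to rt; then 3 M NaOH, 30% H2O2, 0 °C to rt
Reagents that add atoms: hydrogen peroxide, OO
Why: 9-BBN should add only to the terminal CH2 of the vinyl group (boron at C12), after which borane adds to the remaining trisubstituted C8=C9 bond with boron at C8 from the α face, anti to the axial C10 CH2OTBS group, so that syn addition places hydrogen at C9 on the α face (arm β), and alkaline peroxide oxidises both C–B bonds with retention (hydroboration–oxidation).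

Step 12
Reactants: 21 the diol
Product: 22 methyl 20-(tert-butyldimethylsilyloxy)-12-hydroxy-8-oxo-13,14,15,16,17-pentanorlabdan-19-oate (in equilibrium with its 8,12-hemiketal)
Conditions: aq. NaOCl (1.2 equiv), AcOH, rt
Reagents that add atoms: none
Why: Hypochlorous acid in acetic acid oxidises secondary alcohols much faster than primary ones, and the γ-hydroxy ketone formed is further shielded as its cyclic hemiketal; no alkene is present at this stage, and C9 keeps the equatorial arm.

Step 13
Reactants: 22 the hydroxy ketone
Product: 23 methyl 20-(tert-butyldimethylsilyloxy)-12-hydroxy-13,14,15,16-tetranorlabd-8(17)-en-19-oate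
Conditions: Ph3PCH3Br, KOtBu (4 equiv ylide), THF, rt to 50 °C
Reagents that add atoms: methyltriphenylphosphonium bromide, C[P+](c1ccccc1)(c1ccccc1)c1ccccc1.[Br-]
Why: Wittig methylenation with excess ylide, the first equivalent serving as base for the C12 hydroxyl and the open keto form of the hemiketal being olefinated, as in the methylenation of lactols and of 8-oxolabdanes; any C9 equilibration under these basic conditions should lead to the same equatorial arm.

Step 14
Reactants: 23 the methylene alcohol
Product: 24 methyl 20-(tert-butyldimethylsilyloxy)-12-iodo-13,14,15,16-tetranorlabd-8(17)-en-19-oate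
Conditions: PPh3, I2, imidazole premixed in CH2Cl2, 0 °C; then 23, 0 °C to rt
Reagents that add atoms: iodine, [I][I]
Why: Appel-type iodination by SN2 displacement of the alkoxyphosphonium ion at the unhindered primary carbon; premixing the phosphine and iodine leaves no free iodine, so iodoetherification onto the C8 methylene should not occur.

Step 15
Reactants: 25 α-bromo-γ-butyrolactone (3-bromooxolan-2-one); 26 thiophenol
Product: 27 3-(phenylsulfanyl)oxolan-2-one (racemic)
Conditions: Et3N, CH2Cl2, 0 °C to rt
Reagents that add atoms: none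
Why: SN2 displacement of an activated α-bromo lactone by thiolate gives the sulfur-stabilised lactone pronucleophile.

Step 16
Reactants: 24 the C12 iodide; 27 3-(phenylsulfanyl)oxolan-2-one
Product: 28 methyl 20-(tert-butyldimethylsilyloxy)-13-(phenylsulfanyl)labd-8(17)-en-16,15-olid-19-oate (both C13 epimers)
Conditions: 27, LiN(SiMe3)2, THF, −78 °C; then 24, HMPA, −78 to 0 °C
Reagents that add atoms: none
Why: The sulfur-stabilised lactone enolate is a soft, weakly basic nucleophile that alkylates primary iodides by SN2 in THF/HMPA and should leave the non-enolisable esters and the silyl ether alone; the C13 configuration is irrelevant because the centre becomes sp2 in the next step.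

Step 17
Reactants: 28 the sulfide lactone
Product: 30 methyl 20-(tert-butyldimethylsilyloxy)labda-8(17),13-dien-16,15-olid-19-oate, via sulfoxide 29 (not isolated)
Conditions: mCPBA (1.0 equiv), CH2Cl2, −78 °C; then toluene, CaCO3, 110 °C
Reagents that add atoms: none
Why: One equivalent of peracid at low temperature oxidises the sulfide much faster than the 1,1-disubstituted alkene, and thermal syn-elimination of the sulfoxide toward the ring C14–H should give the conjugated endocyclic butenolide, the standard route to 3-alkylbut-2-enolides.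

Step 18
Reactants: 30 the silyl ether butenolide
Product: 31 methyl 20-hydroxylabda-8(17),13-dien-16,15-olid-19-oate
Conditions: HF·pyridine, pyridine, THF, 0 °C to rt; crude used at once
Reagents that add atoms: none
Why: Fluoride cleavage of the Si–O bond under buffered, mildly acidic conditions never forms the alkoxide, which should hold back lactonisation onto the C19 ester and spare the butenolide and the exocyclic alkene.

Step 19
Reactants: 31 the C20 alcohol
Product: 32 methyl 20-oxolabda-8(17),13-dien-16,15-olid-19-oate (CNP0175906.1)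
Conditions: Dess–Martin periodinane, CH2Cl2, 0 °C to rt
Reagents that add atoms: none
Why: Dess–Martin oxidation takes a neopentyl primary alcohol to the non-enolisable aldehyde under neutral conditions without over-oxidation and should leave both alkenes, the lactone and the ester untouched.

**Compound list**

1 | methyl propanoate | CCC(=O)OC | starting material
2 | methyl formate | COC=O | starting material
3 | methyl 2-formylpropanoate (racemic) | COC(=O)C(C)C=O | intermediate
4 | tert-butyl 2-oxocyclohexane-1-carboxylate | CC(C)(C)OC(=O)C1CCCCC1=O | starting material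
5 | tert-butyl 2-oxo-1-(phenylselanyl)cyclohexane-1-carboxylate (not isolated) | CC(C)(C)OC(=O)C1([Se]c2ccccc2)CCCCC1=O | intermediate
6 | tert-butyl 2-oxo-1-(phenylseleninyl)cyclohexane-1-carboxylate (not isolated) | CC(C)(C)OC(=O)C1([Se](=O)c2ccccc2)CCCCC1=O | intermediate
7 | tert-butyl 6-oxocyclohex-1-ene-1-carboxylate | CC(C)(C)OC(=O)C1=CCCCC1=O | intermediate
8 | allyl bromide | C=CCBr | starting material
9 | tert-butyl (2R)-2-[(2R)-1-methoxy-2-methyl-1,3-dioxopropan-2-yl]-6-oxocyclohexane-1-carboxylate (C1 epimers and enol; not isolated) | CC(C)(C)OC(=O)C1C(=O)CCC[C@H]1[C@](C)(C=O)C(=O)OC | intermediate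
10 | tert-butyl (1R,2S)-2-[(2R)-1-methoxy-2-methyl-1,3-dioxopropan-2-yl]-6-oxo-1-(prop-2-en-1-yl)cyclohexane-1-carboxylate | C=CC[C@]1(C(=O)OC(C)(C)C)C(=O)CCC[C@H]1[C@](C)(C=O)C(=O)OC | intermediate
11 | tert-butyl (1R,2S)-2-[(2S)-1-methoxy-2-methyl-1-oxobut-3-en-2-yl]-6-oxo-1-(prop-2-en-1-yl)cyclohexane-1-carboxylate | C=CC[C@]1(C(=O)OC(C)(C)C)C(=O)CCC[C@H]1[C@](C)(C=C)C(=O)OC | intermediate
12 | 20-tert-butyl 19-methyl 9-oxo-11,12,13,14,15,16,17-heptanorlabd-2-ene-19,20-dioate (not isolated) | C1CC[C@@H]2[C@](C(=O)OC(C)(C)C)(CC=C[C@]2(C)C(=O)OC)C1=O | intermediate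
13 | 20-tert-butyl 19-methyl 9-oxo-11,12,13,14,15,16,17-heptanorlabdane-19,20-dioate | C1CC[C@@H]2[C@](C(=O)OC(C)(C)C)(CCC[C@]2(C)C(=O)OC)C1=O | intermediate
14 | 20-tert-butyl 19-methyl 9-(trifluoromethanesulfonyloxy)-11,12,13,14,15,16,17-heptanorlabd-8-ene-19,20-dioate | C=1CC[C@@H]2[C@](C(=O)OC(C)(C)C)(CCC[C@]2(C)C(=O)OC)C=1OS(=O)(=O)C(F)(F)F | intermediate
15 | C20 acid of 14 (C19 methyl ester retained) | C=1CC[C@@H]2[C@](C(=O)O)(CCC[C@]2(C)C(=O)OC)C=1OS(=O)(=O)C(F)(F)F | intermediate
16 | methyl 20-hydroxy-9-(trifluoromethanesulfonyloxy)-11,12,13,14,15,16,17-heptanorlabd-8-en-19-oate | C=1CC[C@@H]2[C@](CO)(CCC[C@]2(C)C(=O)OC)C=1OS(=O)(=O)C(F)(F)F | intermediate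
17 | methyl 20-(tert-butyldimethylsilyloxy)-9-(trifluoromethanesulfonyloxy)-11,12,13,14,15,16,17-heptanorlabd-8-en-19-oate | C=1CC[C@@H]2[C@](CO[Si](C)(C)C(C)(C)C)(CCC[C@]2(C)C(=O)OC)C=1OS(=O)(=O)C(F)(F)F | intermediate
18 | methyl 20-(tert-butyldimethylsilyloxy)-13,14,15,16,17-pentanorlabda-8,11-dien-19-oate | C=1CC[C@@H]2[C@](CO[Si](C)(C)C(C)(C)C)(CCC[C@]2(C)C(=O)OC)C=1C=C | intermediate
19 | methyl 12-(9-borabicyclo[3.3.1]nonan-9-yl)-20-(tert-butyldimethylsilyloxy)-13,14,15,16,17-pentanorlabd-8-en-19-oate (not isolated) | C=1CC[C@@H]2[C@](CO[Si](C)(C)C(C)(C)C)(CCC[C@]2(C)C(=O)OC)C=1CCB1C2CCCC1CCC2 | intermediate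
20 | 8α-boranyl derivative of 19 (9α-H; not isolated) | [C@@H]1(B)CC[C@@H]2[C@](CO[Si](C)(C)C(C)(C)C)(CCC[C@]2(C)C(=O)OC)[C@H]1CCB1C2CCCC1CCC2 | intermediate
21 | methyl 20-(tert-butyldimethylsilyloxy)-8α,12-dihydroxy-13,14,15,16,17-pentanorlabdan-19-oate | [C@@H]1(O)CC[C@@H]2[C@](CO[Si](C)(C)C(C)(C)C)(CCC[C@]2(C)C(=O)OC)[C@H]1CCO | intermediate
22 | methyl 20-(tert-butyldimethylsilyloxy)-12-hydroxy-8-oxo-13,14,15,16,17-pentanorlabdan-19-oate | O=C1CC[C@@H]2[C@](CO[Si](C)(C)C(C)(C)C)(CCC[C@]2(C)C(=O)OC)[C@H]1CCO | intermediate
23 | methyl 20-(tert-butyldimethylsilyloxy)-12-hydroxy-13,14,15,16-tetranorlabd-8(17)-en-19-oate | C=C1CC[C@@H]2[C@](CO[Si](C)(C)C(C)(C)C)(CCC[C@]2(C)C(=O)OC)[C@H]1CCO | intermediate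
24 | methyl 20-(tert-butyldimethylsilyloxy)-12-iodo-13,14,15,16-tetranorlabd-8(17)-en-19-oate | C=C1CC[C@@H]2[C@](CO[Si](C)(C)C(C)(C)C)(CCC[C@]2(C)C(=O)OC)[C@H]1CCI | intermediate
25 | α-bromo-γ-butyrolactone (3-bromooxolan-2-one, racemic) | BrC1CCOC1=O | starting material
26 | thiophenol | Sc1ccccc1 | starting material
27 | 3-(phenylsulfanyl)oxolan-2-one (racemic) | O=C1OCCC1Sc1ccccc1 | intermediate
28 | methyl 20-(tert-butyldimethylsilyloxy)-13-(phenylsulfanyl)labd-8(17)-en-16,15-olid-19-oate (C13 epimers) | C=C1CC[C@@H]2[C@](CO[Si](C)(C)C(C)(C)C)(CCC[C@]2(C)C(=O)OC)[C@H]1CCC1(Sc2ccccc2)CCOC1=O | intermediate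
29 | 13-(phenylsulfinyl) analogue of 28 (not isolated) | C=C1CC[C@@H]2[C@](CO[Si](C)(C)C(C)(C)C)(CCC[C@]2(C)C(=O)OC)[C@H]1CCC1(S(=O)c2ccccc2)CCOC1=O | intermediate
30 | methyl 20-(tert-butyldimethylsilyloxy)labda-8(17),13-dien-16,15-olid-19-oate | C=C1CC[C@@H]2[C@](CO[Si](C)(C)C(C)(C)C)(CCC[C@]2(C)C(=O)OC)[C@H]1CCC1=CCOC1=O | intermediate
31 | methyl 20-hydroxylabda-8(17),13-dien-16,15-olid-19-oate | C=C1CC[C@@H]2[C@](CO)(CCC[C@]2(C)C(=O)OC)[C@H]1CCC1=CCOC1=O | intermediate
32 | methyl 20-oxolabda-8(17),13-dien-16,15-olid-19-oate (CNP0175906.1) | C=C1CC[C@@H]2[C@](C=O)(CCC[C@]2(C)C(=O)OC)[C@H]1CCC1=CCOC1=O | target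

**Step count and risks**

Total: 19 steps. Longest linear sequence: 17 steps (steps 2–14 and 16–19, from compound 4).

Most likely to fail:

1. Step 3. The catalyst may discriminate poorly between the formyl and ester faces of the donor enolate (C4 epimers), the Michael addition may reverse under the basic allylation conditions, and some O-allylation may occur. The fallback sets out from 3 and 7 and returns at 10. Compound 3 is condensed with 1-phenylethylamine (the enantiomer that delivers the required C4/C5 configuration) to the enamino ester methyl (Z)-2-methyl-3-[(1-phenylethyl)amino]prop-2-enoate F1. This chiral secondary enamine is added to enone 7 in THF at room temperature in an auxiliary-controlled aza-ene-type Michael reaction to give the aldimine adduct F2. Aqueous acetic acid hydrolyses F2 to the Michael adduct 9, which is now isolated. Compound 9 is then C-allylated under neutral Tsuji–Trost conditions (allyl methyl carbonate, Pd(PPh3)4, THF), anti to the C5 substituent, to give 10.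

2. Step 11. The conjugated diene may be hydroborated unselectively (1,4-addition or allylborane formation with transposition), and addition to the hindered trisubstituted alkene may stall. The fallback sets out from triflate 17 and returns at hydroxy ketone 22, so the two-carbon arm arrives saturated and oxygenated and step 12 is bypassed as well. Triflate 17 is coupled with potassium (2-benzyloxyethyl)trifluoroborate in a B-alkyl Suzuki–Miyaura reaction (PdCl2(dppf), Cs2CO3, THF/H2O, 80 °C) to give the benzyl ether alkene methyl 12-(benzyloxy)-20-(tert-butyldimethylsilyloxy)-13,14,15,16,17-pentanorlabd-8-en-19-oate F3. Hydroboration–oxidation (BH3·THF, then NaOH/H2O2) gives the 8α-alcohol F4, and Dess–Martin oxidation gives the 8-ketone F5. Hydrogenolysis (H2, Pd/C, EtOAc) then frees the C12 hydroxyl to give 22.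

3. Step 13. The hydroxy ketone may rest as its cyclic hemiketal and resist olefination, and the alkoxide formed under the strongly basic conditions may open other pathways. The fallback sets out from diol 21 and returns at 23; it also avoids the selective oxidation of step 12. The primary hydroxyl of 21 is silylated selectively (Et3SiCl, imidazole, CH2Cl2, −78 °C) to the mono(triethylsilyl) ether methyl 8α-hydroxy-20-(tert-butyldimethylsilyloxy)-12-(triethylsilyloxy)-13,14,15,16,17-pentanorlabdan-19-oate F6. Dess–Martin oxidation gives the 8-ketone F7, and Wittig methylenation (Ph3P=CH2, THF) gives the 8(17)-alkene F8. Pyridinium p-toluenesulfonate in methanol then removes only the unhindered triethylsilyl group to give 23.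

**Further compounds**

F1 | step 3 | methyl (Z)-2-methyl-3-[(1-phenylethyl)amino]prop-2-enoate (one enantiomer; auxiliary drawn without its configuration here and in F2) | COC(=O)/C(C)=C\NC(C)c1ccccc1
F2 | step 3 | tert-butyl (2R)-2-{(2R)-1-methoxy-2-methyl-1-oxo-3-[(1-phenylethyl)imino]propan-2-yl}-6-oxocyclohexane-1-carboxylate | CC(C)(C)OC(=O)C1C(=O)CCC[C@H]1[C@](C)(C=NC(C)c1ccccc1)C(=O)OC
F3 | step 11 | methyl 12-(benzyloxy)-20-(tert-butyldimethylsilyloxy)-13,14,15,16,17-pentanorlabd-8-en-19-oate | C=1CC[C@@H]2[C@](CO[Si](C)(C)C(C)(C)C)(CCC[C@]2(C)C(=O)OC)C=1CCOCc1ccccc1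
F4 | step 11 | methyl 12-(benzyloxy)-8α-hydroxy-20-(tert-butyldimethylsilyloxy)-13,14,15,16,17-pentanorlabdan-19-oate | [C@@H]1(O)CC[C@@H]2[C@](CO[Si](C)(C)C(C)(C)C)(CCC[C@]2(C)C(=O)OC)[C@H]1CCOCc1ccccc1
F5 | step 11 | methyl 12-(benzyloxy)-8-oxo-20-(tert-butyldimethylsilyloxy)-13,14,15,16,17-pentanorlabdan-19-oate | O=C1CC[C@@H]2[C@](CO[Si](C)(C)C(C)(C)C)(CCC[C@]2(C)C(=O)OC)[C@H]1CCOCc1ccccc1
F6 | step 13 | methyl 8α-hydroxy-20-(tert-butyldimethylsilyloxy)-12-(triethylsilyloxy)-13,14,15,16,17-pentanorlabdan-19-oate | [C@@H]1(O)CC[C@@H]2[C@](CO[Si](C)(C)C(C)(C)C)(CCC[C@]2(C)C(=O)OC)[C@H]1CCO[Si](CC)(CC)CC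
F7 | step 13 | methyl 8-oxo-20-(tert-butyldimethylsilyloxy)-12-(triethylsilyloxy)-13,14,15,16,17-pentanorlabdan-19-oate | O=C1CC[C@@H]2[C@](CO[Si](C)(C)C(C)(C)C)(CCC[C@]2(C)C(=O)OC)[C@H]1CCO[Si](CC)(CC)CC
F8 | step 13 | methyl 20-(tert-butyldimethylsilyloxy)-12-(triethylsilyloxy)-13,14,15,16-tetranorlabd-8(17)-en-19-oate | C=C1CC[C@@H]2[C@](CO[Si](C)(C)C(C)(C)C)(CCC[C@]2(C)C(=O)OC)[C@H]1CCO[Si](CC)(CC)CC
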